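Readings and results are calculated with made-up constants, and the scatter is random.

4 questions stood on the board, and the first 3 ask how much electrophile has gone at the end.

| flask | electrophile | nucleophile | remark | time |
|---|---|---|---|---|
| autumn | 0.80 M | 1.1 equiv | run made earlier |  |
| noon | 0.80 M | 3.2 equiv | run made earlier |  |
| amber | 0.80 M | 0.900 equiv |  | 6.0 h |
| violet | 0.80 M | 1.40 equiv |  | 6.0 h |
| red | 0.80 M | 2.00 equiv |  | 6.0 h |

| run | time / h | electrophile / % | product / % |
|---|---|---|---|
| autumn | 0.500 | 88 | 6 |
| autumn | 1.33 | 74 | 18 |
| autumn | 2.50 | 61 | 25 |
| autumn | 4.00 | 52 | 33 |
| noon | 0.333 | 77 | 15 |
| noon | 0.833 | 56 | 31 |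
| noon | 2.00 | 34 | 47 |
| noon | 4.00 | 18 | 68 |

(each reading ± 1.5 percentage points)

- in percentages every species weighs as the electrophile in it: one idle adduct counts as two
- for product the idle adduct is counted in
- what was read earlier has a scatter of 1.5 percentage points, one standard deviation
- what may be going on: electrophile + nucleophile <-> acid set free + product; nucleophile + acid set free <-> protonated nucleophile; electrophile + product <-> idle adduct
- in an amount of product, one idle adduct counts as one product
- what has gone from electrophile into another species counts as reacted, even if it can come back

- part of the electrophile that has reacted at the end, amber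
- part of the electrophile that has reacted at the end, violet
- part of the electrophile that has reacted at the end, red
- what raising the equivalents of nucleophile from its lowest to its highest value here does to the part of the electrophile that has reacted (changes below 5 percentage points count as none) (it falls / it rises / no change)

1. I began with the bookkeeping. One idle adduct counts once in product and twice in the balance. So the reacted part equals product plus the adduct gap g, the whole charge minus electrophile minus product.

2. The fast rung came next. I took Q as gap over electrophile times free product, where free product is product minus gap, all as fractions. In noon, Q read 1.48 at 0.333 h and 1.44 at 4.00 h, so I let the adduct follow product without delay.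

3. The last readings gave a gap of 15 percentage points in autumn and 14 points in noon, although product stood at 33% and 68%. I carried their mean, the adduct gap g = 14 points.

4. The slow rung was product formation, the rate-limiting step. I assumed that a second nucleophile takes up each acid set free. With product x and n equivalents, the rate is k(a − x)(n − 2x), where a is the whole charge minus g, here 85.5%. Integrating to the last readings gave k = 0.176 h⁻¹ from autumn and 0.173 h⁻¹ from noon, per equivalent, and I used the mean, 0.174 h⁻¹. For amber, 1/(kn) is 6.37 h, longer than the 0.333 h of the first noon reading, where Q already stood at its later level, and close to the 6.0 h allowed.

5. My reckoning gave product of 33.2% in amber, 47.5% in violet and 60.7% in red. Adding g gave 47.7%, 62.0% and 75.2%, a rise of 27 points, more than the margin.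

6. The forecast gave 47%, 62% and 74%, and it rises: “Reacted electrophile rises with equivalents”.

7. The flasks gave 49.2%, 64.5% and 76.1%; the answer to the trend is it rises, by 27 points.

    electrophile + nucleophile ⇌ acid set free + product (K = 1.48, k = 5.75 × 10⁻⁵ M⁻¹ s⁻¹)
    nucleophile + acid set free ⇌ protonated nucleophile, settled at all times (K = 56.0 M⁻¹)
    electrophile + product ⇌ idle adduct, settled at all times (K = 2.20 M⁻¹)

In red at 6.00 h, the reacted part exceeded product by 17 points, half of the idle adduct's 34.8%, against my g of 14 points. The flask like red but with 0.800 equiv of nucleophile held product of 30.4%; adding g gives 44.9%, and its reacted part stood at 45.3%.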